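**Plan**
- Retrosynthesis: the S–O bonds at O3 and O4' are cut first, then the three benzyl ethers; O3 and the C4 carbonyl are traced back to the C3=C4 alkene of a flav-3-ene.
- Ring C is then opened at C4–C4a and O1–C2 to an aryl 1-arylpropargyl ether, which is cut at O1–C2 (ring A phenol plus propargylic alcohol) and at C2–C3 (ring B aldehyde plus ethynyl Grignard reagent).
- Forward: the ring B aldehyde is protected (4'-OMOM, 3'-OBn), ethynylated and etherified with the ring A phenol; heating closes ring C; dihydroxylation and double oxidation give the flavonol; MOM removal, bis-sulfation and hydrogenolysis finish.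
- Enabling feature: ring A is a 3,5-bis(benzyloxy)phenyl ether whose two ortho carbons (future C4a and C8) are mirror-related, and ring C is a pyran whose O1–C2 bond is benzylic to ring B, so it can be broken and re-formed thermally.
- Stereochemistry: the target is achiral; C2 (from step 3 on) and C3/C4 (step 6) are racemic, transient centres that are erased in step 7.

Key step: step 5

Assumption: the target is drawn as the free bis(hydrogen sulfate), so 16 and 17 are named and drawn in that protonation state; in the flask they would be carried as sodium salts, and 17 would be released at the end by a short pass through an H+-form resin. Phenol 6 and Grignard reagent 4 are taken as purchased.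

**Step 1**
Reactants: 1 3,4-dihydroxybenzaldehyde
Product: 2 3-hydroxy-4-(methoxymethoxy)benzaldehyde
Conditions: MOMCl (1.05 equiv), K2CO3 (1.2 equiv), acetone, 0 °C to rt
Reagents that add atoms: chloromethyl methyl ether (MOMCl), COCCl
Why: Williamson-type O-alkylation; with one equivalent of weak base only the more acidic 4-OH (para to the formyl group) is deprotonated, so the MOM group should go selectively to O4.

**Step 2**
Reactants: 2 3-hydroxy-4-(methoxymethoxy)benzaldehyde
Product: 3 3-(benzyloxy)-4-(methoxymethoxy)benzaldehyde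
Conditions: BnBr, K2CO3, DMF, rt
Reagents that add atoms: benzyl bromide, BrCc1ccccc1
Why: Williamson ether synthesis on the remaining phenol; the MOM acetal and the aldehyde are inert to K2CO3 and BnBr.

**Step 3**
Reactants: 3 3-(benzyloxy)-4-(methoxymethoxy)benzaldehyde; 4 ethynylmagnesium bromide
Product: 5 1-[3-(benzyloxy)-4-(methoxymethoxy)phenyl]prop-2-yn-1-ol (racemic)
Conditions: HC≡CMgBr (0.5 M in THF), THF, 0 °C; aq NH4Cl
Reagents that add atoms: none
Why: Grignard 1,2-addition of an alkynyl nucleophile to an aryl aldehyde; the carbinol centre forms without control and is racemic, which is harmless because it is lost later.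

**Step 4**
Reactants: 5 1-[3-(benzyloxy)-4-(methoxymethoxy)phenyl]prop-2-yn-1-ol; 6 3,5-bis(benzyloxy)phenol
Product: 7 1,3-bis(benzyloxy)-5-({1-[3-(benzyloxy)-4-(methoxymethoxy)phenyl]prop-2-yn-1-yl}oxy)benzene (racemic)
Conditions: PPh3, DIAD, THF, 0 °C to rt
Reagents that add atoms: none
Why: Mitsunobu etherification of a secondary propargylic alcohol with a phenol goes by SN2 displacement of the oxyphosphonium ion (inversion, irrelevant for the racemate), and the neutral conditions spare the MOM and benzyl ethers.

**Step 5**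
Reactants: 7 1,3-bis(benzyloxy)-5-({1-[3-(benzyloxy)-4-(methoxymethoxy)phenyl]prop-2-yn-1-yl}oxy)benzene
Product: 11 5,7-bis(benzyloxy)-2-[3-(benzyloxy)-4-(methoxymethoxy)phenyl]-2H-chromene (racemic flav-3-ene), via allenyl dienone 8 (not isolated), via o-allenylphenol 9 (not isolated), via o-quinone methide 10 (not isolated)
Conditions: PhNEt2 (0.05 M), 180 °C, Ar, dark
Reagents that add atoms: none
Why: Heating should trigger a [3,3] shift that joins an ortho carbon of ring A (future C4a) to the alkyne terminus (future C4) and breaks the benzylic O1–C2 bond, giving allenyl dienone 8, which enolises to o-allenylphenol 9; a 1,5-hydrogen shift from the phenol OH to the central allene carbon then gives the (Z)-o-quinone methide 10, which re-forms O1–C2 by thermal oxa-6π electrocyclisation. The closest known reaction is the thermal aryl propargyl ether Claisen rearrangement to 2H-chromenes. Ring C closes as a six-membered pyran by disrotatory 6π electrocyclisation of the 1-oxatriene, which is possible because the hydrogen shift places the vinyl group syn to the dienone carbonyl. C2 is created anew from the achiral quinone methide with no controlling element, so 11 is racemic, which is acceptable because C2 becomes sp2 in step 7. The only selectivity needed is the choice of ortho carbon, and the mirror symmetry of the 3,5-bis(benzyloxy)phenyl ring makes both ortho C–H positions identical. The basic, fluoride-free amine solvent should keep the benzylic ether and the MOM acetal from ionising and disfavour the benzofuran pathway.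

**Step 6**
Reactants: 11 5,7-bis(benzyloxy)-2-[3-(benzyloxy)-4-(methoxymethoxy)phenyl]-2H-chromene
Product: 12 rac-(2R,3S,4S)-5,7-bis(benzyloxy)-2-[3-(benzyloxy)-4-(methoxymethoxy)phenyl]-3,4-dihydro-2H-chromene-3,4-diol (2,3-trans-3,4-cis)
Conditions: OsO4 (2 mol%), NMO, acetone/H2O, rt
Reagents that add atoms: osmium tetroxide, O=[Os](=O)(=O)=O; N-methylmorpholine N-oxide, C[N+]1([O-])CCOCC1; water, O
Why: Catalytic OsO4/NMO syn-dihydroxylation of the electron-rich cis-disubstituted C3=C4 bond; the reagent should add anti to the C2 aryl group to give the 2,3-trans-3,4-cis diol, and any other diastereomer would converge in step 7.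

**Step 7**
Reactants: 12 rac-(2R,3S,4S)-5,7-bis(benzyloxy)-2-[3-(benzyloxy)-4-(methoxymethoxy)phenyl]-3,4-dihydro-2H-chromene-3,4-diol
Product: 14 5,7-bis(benzyloxy)-2-[3-(benzyloxy)-4-(methoxymethoxy)phenyl]-3-hydroxy-4H-chromen-4-one, via chromane-3,4-dione 13 (not isolated)
Conditions: IBX (3 equiv), DMSO, rt
Reagents that add atoms: none
Why: IBX in DMSO is known to oxidise vicinal diols to α-diketones without C–C cleavage, and dione 13, with its acidic C2–H next to the C3 ketone, should tautomerise spontaneously to the aromatic 3-hydroxy-4-pyranone, erasing all three stereocentres.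

**Step 8**
Reactants: 14 5,7-bis(benzyloxy)-2-[3-(benzyloxy)-4-(methoxymethoxy)phenyl]-3-hydroxy-4H-chromen-4-one
Product: 15 5,7-bis(benzyloxy)-2-[3-(benzyloxy)-4-hydroxyphenyl]-3-hydroxy-4H-chromen-4-one
Conditions: HCl (2 M), MeOH/THF, 45 °C
Reagents that add atoms: none
Why: Acid-catalysed transacetalisation to methanol cleaves the aryl MOM ether, while benzyl ethers and the flavonol core are stable to dilute methanolic HCl.

**Step 9**
Reactants: 15 5,7-bis(benzyloxy)-2-[3-(benzyloxy)-4-hydroxyphenyl]-3-hydroxy-4H-chromen-4-one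
Product: 16 5,7-bis(benzyloxy)-2-[3-(benzyloxy)-4-(sulfooxy)phenyl]-4-oxo-4H-chromen-3-yl hydrogen sulfate
Conditions: SO3·pyridine (8 equiv), pyridine, 50 °C; then Na+-form cation-exchange resin, MeOH/H2O
Reagents that add atoms: sulfur trioxide–pyridine complex (SO3·pyridine), O=S(=O)([O-])[n+]1ccccc1
Why: O-sulfation of hydroxyl groups with SO3·pyridine; only O3 and O4' are free, so excess reagent should give the bis-sulfate with no regiochemical ambiguity.

**Step 10**
Reactants: 16 5,7-bis(benzyloxy)-2-[3-(benzyloxy)-4-(sulfooxy)phenyl]-4-oxo-4H-chromen-3-yl hydrogen sulfate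
Product: 17 quercetin 3,4'-bissulfate, 5,7-dihydroxy-2-[3-hydroxy-4-(sulfooxy)phenyl]-4-oxo-4H-chromen-3-yl hydrogen sulfate
Conditions: H2 (1 atm), 10% Pd/C, MeOH/H2O, rt; then H+-form cation-exchange resin, 0 °C
Reagents that add atoms: none
Why: Hydrogenolysis of aryl benzyl ethers over Pd/C; aryl sulfate monoester salts and the flavonol C2=C3 bond should be inert to hydrogen at 1 atm, and the pyridine-free sodium salt avoids catalyst inhibition.

**Compound list**
1 | 3,4-dihydroxybenzaldehyde | O=Cc1ccc(O)c(O)c1 | starting material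
2 | 3-hydroxy-4-(methoxymethoxy)benzaldehyde | O=Cc1ccc(OCOC)c(O)c1 | intermediate
3 | 3-(benzyloxy)-4-(methoxymethoxy)benzaldehyde | O=Cc1ccc(OCOC)c(OCc2ccccc2)c1 | intermediate
4 | ethynylmagnesium bromide | C#C[Mg]Br | starting material
5 | 1-[3-(benzyloxy)-4-(methoxymethoxy)phenyl]prop-2-yn-1-ol (racemic, R enantiomer drawn) | C#C[C@@H](O)c1ccc(OCOC)c(OCc2ccccc2)c1 | intermediate
6 | 3,5-bis(benzyloxy)phenol | Oc1cc(OCc2ccccc2)cc(OCc2ccccc2)c1 | starting material
7 | 1,3-bis(benzyloxy)-5-({1-[3-(benzyloxy)-4-(methoxymethoxy)phenyl]prop-2-yn-1-yl}oxy)benzene (racemic, S enantiomer drawn) | C#C[C@H](Oc1cc(OCc2ccccc2)cc(OCc2ccccc2)c1)c1ccc(OCOC)c(OCc2ccccc2)c1 | intermediate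
8 | 3,5-bis(benzyloxy)-6-{3-[3-(benzyloxy)-4-(methoxymethoxy)phenyl]propa-1,2-dien-1-yl}cyclohexa-2,4-dien-1-one (transient, stereoisomer mixture) | O=C1C=C(OCc2ccccc2)C=C(OCc2ccccc2)C1C=C=Cc1ccc(OCOC)c(OCc2ccccc2)c1 | intermediate
9 | 3,5-bis(benzyloxy)-2-{3-[3-(benzyloxy)-4-(methoxymethoxy)phenyl]propa-1,2-dien-1-yl}phenol (transient, racemic allene) | Oc1cc(OCc2ccccc2)cc(OCc2ccccc2)c1C=C=Cc1ccc(OCOC)c(OCc2ccccc2)c1 | intermediate
10 | (6Z)-3,5-bis(benzyloxy)-6-{3-[3-(benzyloxy)-4-(methoxymethoxy)phenyl]prop-2-en-1-ylidene}cyclohexa-2,4-dien-1-one (transient, styryl geometry open) | O=C1C=C(OCc2ccccc2)C=C(OCc2ccccc2)/C1=C/C=Cc1ccc(OCOC)c(OCc2ccccc2)c1 | intermediate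
11 | 5,7-bis(benzyloxy)-2-[3-(benzyloxy)-4-(methoxymethoxy)phenyl]-2H-chromene (racemic, 2R enantiomer drawn) | C1=C[C@H](c2ccc(OCOC)c(OCc3ccccc3)c2)Oc2cc(OCc3ccccc3)cc(OCc3ccccc3)c12 | intermediate
12 | rac-(2R,3S,4S)-5,7-bis(benzyloxy)-2-[3-(benzyloxy)-4-(methoxymethoxy)phenyl]-3,4-dihydro-2H-chromene-3,4-diol (2S,3R,4R enantiomer drawn) | O[C@H]1[C@H](c2ccc(OCOC)c(OCc3ccccc3)c2)Oc2cc(OCc3ccccc3)cc(OCc3ccccc3)c2[C@H]1O | intermediate
13 | 5,7-bis(benzyloxy)-2-[3-(benzyloxy)-4-(methoxymethoxy)phenyl]-2H-chromene-3,4-dione (racemic, 2S enantiomer drawn) | O=C1[C@H](c2ccc(OCOC)c(OCc3ccccc3)c2)Oc2cc(OCc3ccccc3)cc(OCc3ccccc3)c2C1=O | intermediate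
14 | 5,7-bis(benzyloxy)-2-[3-(benzyloxy)-4-(methoxymethoxy)phenyl]-3-hydroxy-4H-chromen-4-one | O=c1c(O)c(-c2ccc(OCOC)c(OCc3ccccc3)c2)oc2cc(OCc3ccccc3)cc(OCc3ccccc3)c12 | intermediate
15 | 5,7-bis(benzyloxy)-2-[3-(benzyloxy)-4-hydroxyphenyl]-3-hydroxy-4H-chromen-4-one | O=c1c(O)c(-c2ccc(O)c(OCc3ccccc3)c2)oc2cc(OCc3ccccc3)cc(OCc3ccccc3)c12 | intermediate
16 | 5,7-bis(benzyloxy)-2-[3-(benzyloxy)-4-(sulfooxy)phenyl]-4-oxo-4H-chromen-3-yl hydrogen sulfate | O=c1c(OS(=O)(=O)O)c(-c2ccc(OS(=O)(=O)O)c(OCc3ccccc3)c2)oc2cc(OCc3ccccc3)cc(OCc3ccccc3)c12 | intermediate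
17 | quercetin 3,4'-bissulfate | O=c1c(OS(=O)(=O)O)c(-c2ccc(OS(=O)(=O)O)c(O)c2)oc2cc(O)cc(O)c12 | target

**Step count and risks**
Total steps: 10. Longest linear sequence: 10 steps (1 to 17); 4 and 6 enter as purchased materials.

Steps most likely to fail:

1. Step 5. Ionisation of the doubly activated benzylic, propargylic C–O bond or oligomerisation of the o-quinone methide at 180 °C may outrun the concerted shift and ring closure. Fallback: setting out from 7, a cationic gold catalyst (Ph3PAuNTf2, 2 mol%, CH2Cl2, rt) would activate the alkyne for 6-endo-dig hydroarylation by the electron-rich ortho carbon of ring A. This forms C4–C4a directly without breaking O1–C2 and comes back to the route at 11. This fallback makes no new compound (F0).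

2. Step 4. Ionisation of the electron-rich propargylic oxyphosphonium ion may lead to C-alkylation of ring A or to SN2' attack at the alkyne terminus instead of O-alkylation with inversion. Fallback: setting out from 5, acylation with methyl chloroformate and pyridine (CH2Cl2, 0 °C) would give 1-[3-(benzyloxy)-4-(methoxymethoxy)phenyl]prop-2-yn-1-yl methyl carbonate F1. Copper-catalysed propargylic etherification of F1 with phenol 6 (CuOTf·1/2C6H6 with a 2,6-bis(oxazolinyl)pyridine ligand, iPr2NEt, 0 °C) would proceed through a copper allenylidene that is attacked by the phenoxide oxygen at the propargylic carbon, with loss of CO2 and methanol. This comes back to the route at 7.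

3. Step 7. Oxidative cleavage of the C3–C4 glycol, stalling at an α-ketol, or over-oxidation of the product enol may compete with the clean double oxidation. Fallback: setting out from 12, MnO2 (CH2Cl2, rt) would oxidise only the benzylic C4 carbinol to the trans-dihydroflavonol rac-(2R,3R)-5,7-bis(benzyloxy)-2-[3-(benzyloxy)-4-(methoxymethoxy)phenyl]-3-hydroxychroman-4-one F2. With the glycol motif removed, a single alcohol oxidation of F2 with Dess–Martin periodinane (NaHCO3, CH2Cl2, 0 °C) would give dione 13, which tautomerises as before. This comes back to the route at 14.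

**Further compounds**
F0 | step 5 | none | none
F1 | step 4 | 1-[3-(benzyloxy)-4-(methoxymethoxy)phenyl]prop-2-yn-1-yl methyl carbonate (racemic, R enantiomer drawn) | C#C[C@@H](OC(=O)OC)c1ccc(OCOC)c(OCc2ccccc2)c1
F2 | step 7 | rac-(2R,3R)-5,7-bis(benzyloxy)-2-[3-(benzyloxy)-4-(methoxymethoxy)phenyl]-3-hydroxychroman-4-one (2S,3S enantiomer drawn) | O[C@H]1[C@H](c2ccc(OCOC)c(OCc3ccccc3)c2)Oc2cc(OCc3ccccc3)cc(OCc3ccccc3)c2C1=O
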